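The target is treated as an oxygen-poor cyclophane that receives two of its four oxygens last. In ring A (ether O at C1′, chain at C3′) the C5′–H, and in ring B (ether O at C1, O at C2, chain at C6) the C4–H, are the only aromatic C–H bonds with no ortho neighbour. One iridium-catalysed double C–H borylation/oxidation of the saturated, mono-methoxy 20-membered diaryl ether therefore installs both meta-hydroxyls in a single operation. Its precursor needs no resorcinol or hydroxyquinol building block: it is stitched from two mono-oxygenated benzaldehydes by SNAr and a two-fold Wittig ring closure with a C12 bis-ylide.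

Key step: step 5

Remark: the target has no stereocentre and no stereogenic double bond, so it is one achiral compound and no step has to control configuration; the alkene geometry of intermediate 8 is erased by hydrogenation.

Locants used below: ring A (one OH) carries the ether oxygen at C1′, the chain at C3′ and OH at C5′; ring B carries the ether oxygen at C1, OH at C2 and C4, and the chain at C6. The chain has 14 CH2 groups and the macrocycle is 20-membered.

Step 1
Reactants: 1 3-hydroxybenzaldehyde; 2 2-fluoro-3-methoxybenzaldehyde
Product: 3 2-(3-formylphenoxy)-3-methoxybenzaldehyde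
Conditions: K2CO3 (1.5 equiv), DMAc, 130 °C
Reagents that add atoms: none
Why: Nucleophilic aromatic substitution (SNAr, addition–elimination) in which the ortho formyl group of 2 stabilises the Meisenheimer intermediate, both aldehydes are non-enolisable and should survive carbonate, and the activating formyl carbon later becomes chain carbon 1.

Step 2
Reactants: 4 1,12-dibromododecane
Product: 5 dodecane-1,12-diylbis(triphenylphosphonium) dibromide
Conditions: PPh3 (2.2 equiv), MeCN, reflux
Reagents that add atoms: triphenylphosphine, c1ccc(cc1)P(c1ccccc1)c1ccccc1
Why: Two-fold SN2 quaternisation of triphenylphosphine by the primary dibromide (phosphonium salt formation), driven to the bis-salt by excess phosphine.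

Step 3
Reactants: 3 2-(3-formylphenoxy)-3-methoxybenzaldehyde; 5 dodecane-1,12-diylbis(triphenylphosphonium) dibromide
Product: 8 mono-methoxy macrocyclic (Z,Z)-diene (ring B C6–CH=CH–(CH2)10–CH=CH–C3′ ring A; OMe at C2; geometric mixture expected), via bis-ylide 6 (not isolated), via seco ylide-aldehyde 7 (not isolated)
Conditions: 5, KHMDS (2.05 equiv), THF, 0 °C; then the ylide solution and 3 added simultaneously by syringe pump to THF (final ca. 2 mM), rt
Reagents that add atoms: none
Why: Two-fold Wittig olefination in which the first, intermolecular olefination tethers the remaining non-stabilised ylide to the remaining aldehyde, so that under pseudo-high dilution the second olefination should close the unstrained 20-membered ring in preference to chain growth; the alkene geometry is irrelevant and no stereocentre arises.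

Step 4
Reactants: 8 mono-methoxy macrocyclic diene
Product: 9 saturated mono-methoxy macrocycle (the 4,5′-dideoxy-2-O-methyl derivative of the target)
Conditions: H2 (1 atm), 10% Pd/C, EtOAc/EtOH, rt
Reagents that add atoms: none
Why: Heterogeneous catalytic hydrogenation of the two 1,2-disubstituted styrenyl alkenes, to which the diaryl ether and the aryl methyl ether are inert, and which also removes the alkenes before the borylation.

Step 5
Reactants: 9 saturated mono-methoxy macrocycle
Product: 11 2-O-methyl ether of the target (free OH at C4 of ring B plus C5′ of ring A), via bis(pinacolboronate) 10 (not isolated)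
Conditions: [Ir(OMe)(cod)]2 (3 mol %), dtbpy (6 mol %), B2pin2 (3 equiv), THF, 80 °C; concentrate; then 30% aq. H2O2, 2 M aq. NaOH, THF, 0 °C; NH4Cl work-up
Reagents that add atoms: bis(pinacolato)diboron, CC1(C)OB(OC1(C)C)B1OC(C)(C)C(C)(C)O1 (boron and pinacolate of 10); hydrogen peroxide, OO (the two new oxygen atoms of 11)
Why: The (dtbpy)Ir(Bpin)3 complex cleaves an aryl C–H bond by oxidative addition and releases ArBpin by reductive elimination, and basic peroxide then converts each C–B bond into C–O by 1,2-aryl migration at the same carbon. The closest known reaction type is the sterically controlled iridium-catalysed arene C–H borylation with one-pot oxidation, which turns 1,3-disubstituted and 1,2,3-trisubstituted benzenes into the 5-hydroxy compounds. No ring is closed and no stereocentre is formed. The step needs C5′ of ring A and C4 of ring B to react in preference to the other five aromatic C–H bonds and the benzylic CH2 groups. This is secured because the crowded tris(boryl)iridium centre avoids C–H bonds next to a substituent: C2′ is flanked by O and the chain, C4′ and C6′ each have one ortho substituent, C3 is ortho to OMe and C5 is ortho to the chain, while sp2 C–H is favoured over benzylic sp3 C–H with bipyridine ligands. After one borylation per ring every remaining C–H has an ortho neighbour, so the reaction should stop at the bis-boronate.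

Step 6
Reactants: 11 2-O-methyl ether of the target
Product: 12 target (CNP0173380.0)
Conditions: BBr3 (5 equiv), CH2Cl2, −78 → 0 °C; then H2O
Reagents that add atoms: none
Why: Lewis-acid mediated aryl methyl ether cleavage (BBr3 demethylation by O–B complexation and SN2 attack of bromide on the methyl group), in which the diaryl ether offers no sp3 carbon on oxygen and should stay intact, and the free phenols are released from their borate esters on aqueous work-up.

Compound list
1 | 3-hydroxybenzaldehyde | O=Cc1cccc(O)c1 | starting material
2 | 2-fluoro-3-methoxybenzaldehyde | COc1cccc(C=O)c1F | starting material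
3 | 2-(3-formylphenoxy)-3-methoxybenzaldehyde | COc1cccc(C=O)c1Oc1cccc(C=O)c1 | intermediate
4 | 1,12-dibromododecane | BrCCCCCCCCCCCCBr | starting material
5 | dodecane-1,12-diylbis(triphenylphosphonium) dibromide | [Br-].[Br-].c1ccc(cc1)[P+](c1ccccc1)(c1ccccc1)CCCCCCCCCCCC[P+](c1ccccc1)(c1ccccc1)c1ccccc1 | intermediate
6 | bis-ylide, dodecane-1,12-diylidenebis(triphenylphosphorane) (not isolated) | c1ccc(cc1)P(c1ccccc1)(c1ccccc1)=CCCCCCCCCCCC=P(c1ccccc1)(c1ccccc1)c1ccccc1 | intermediate
7 | seco ylide-aldehyde, drawn for first olefination at the ring-A aldehyde; the regioisomer from first olefination at the ring-B aldehyde closes to the same product (not isolated) | COc1cccc(C=O)c1Oc1cccc(c1)/C=C\CCCCCCCCCCC=P(c1ccccc1)(c1ccccc1)c1ccccc1 | intermediate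
8 | mono-methoxy macrocyclic diene, 20-membered: ring B C1–O–C1′ ring A, ring B C6–CH=CH–(CH2)10–CH=CH–C3′ ring A, OMe at C2 (Z,Z drawn; geometric mixture expected) | COc1cccc(/C=C\CCCCCCCCCC/C=C\c2cccc(c2)O3)c13 | intermediate
9 | saturated mono-methoxy macrocycle: ring B C1–O–C1′ ring A, ring B C6–(CH2)14–C3′ ring A, OMe at C2 | COc1cccc2c1Oc1cccc(c1)CCCCCCCCCCCCCC2 | intermediate
10 | 4,5′-bis(4,4,5,5-tetramethyl-1,3,2-dioxaborolan-2-yl) derivative of 9 (not isolated) | COc1cc(B2OC(C)(C)C(C)(C)O2)cc3c1Oc1cc(B2OC(C)(C)C(C)(C)O2)cc(c1)CCCCCCCCCCCCCC3 | intermediate
11 | 2-O-methyl ether of the target: OH at C4 (ring B) and C5′ (ring A), OMe at C2 | COc1cc(O)cc2c1Oc1cc(O)cc(c1)CCCCCCCCCCCCCC2 | intermediate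
12 | target CNP0173380.0: 20-membered diaryl ether cyclophane with OH at C2, C4 (ring B) and C5′ (ring A) | Oc1cc2cc(c1)Oc1c(O)cc(O)cc1CCCCCCCCCCCCCC2 | target

Total step count: 6. Longest linear sequence: 5 steps (steps 1, 3, 4, 5, 6).

Steps most likely to fail

Step 3. Chain growth by an intermolecular second olefination may outrun ring closure, and the non-stabilised bis-ylide may be slowly quenched during the long addition, so that oligomers and half-reacted material dominate. The fallback sets out from 2 and comes back to the route at 9; it closes the ring by a unimolecular ring-closing metathesis. SNAr of 2 with commercial 3-bromophenol (K2CO3, DMAc, 130 °C) should give 2-(3-bromophenoxy)-3-methoxybenzaldehyde F1. Wittig methylenation (Ph3PCH3Br, KOtBu, THF, 0 °C) should give 2-(3-bromophenoxy)-1-ethenyl-3-methoxybenzene F2. B-alkyl Suzuki–Miyaura coupling of F2 with the mono-adduct of 9-BBN and excess tetradeca-1,13-diene [PdCl2(dppf), aq. K3PO4, THF/DMF, 60 °C] should give 1-ethenyl-3-methoxy-2-[3-(tetradec-13-en-1-yl)phenoxy]benzene F3. Ring-closing metathesis of the styrene with the terminal alkene [RuCl2(H2IMes)(PCy3)(=CHPh), 1,4-benzoquinone, CH2Cl2, 1 mM, 40 °C] should give the macrocyclic monoene F4 (ring B C6–CH=CH–(CH2)12–C3′ ring A), and hydrogenation (H2, Pd/C, EtOAc) should give 9.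

Step 5. The second borylation may stall on the more hindered and more electron-rich ring B, leaving mixtures of mono- and bis-borylated macrocycle; minor borylation next to the small methoxy group may occur; and the para-aryloxyphenol of ring B may be over-oxidised during the peroxide treatment. The fallback sets out from 5 and comes back to the route at 12; it carries all oxygens from the start. Copper-catalysed Ullmann etherification of commercial 3-hydroxy-5-methoxybenzaldehyde with commercial 2-bromo-3,5-dimethoxybenzaldehyde (CuI, N,N-dimethylglycine, Cs2CO3, dioxane, 100 °C) should give 2-(3-formyl-5-methoxyphenoxy)-3,5-dimethoxybenzaldehyde F5. Two-fold Wittig ring closure with bis-ylide 6, generated from 5 as in step 3, should give the trimethoxy macrocyclic diene F6. Hydrogenation (H2, Pd/C) should give the tri-O-methyl ether of the target F7, and BBr3 (CH2Cl2, −78 → 0 °C) should give 12.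

Step 1. Substitution at a fluoride flanked by two ortho substituents, one of them a donor methoxy group, may be slow, and the aldehydes may degrade at the temperature then required. The fallback sets out from 1 and comes back to the route at 3: copper-catalysed Ullmann etherification of 1 with commercial 2-bromo-3-methoxybenzaldehyde (CuI, N,N-dimethylglycine, Cs2CO3, dioxane, 100 °C) should give 3 directly and makes no new compound (F0).

Further compounds
F1 | step 3 | 2-(3-bromophenoxy)-3-methoxybenzaldehyde | COc1cccc(C=O)c1Oc1cccc(Br)c1
F2 | step 3 | 2-(3-bromophenoxy)-1-ethenyl-3-methoxybenzene | COc1cccc(C=C)c1Oc1cccc(Br)c1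
F3 | step 3 | 1-ethenyl-3-methoxy-2-[3-(tetradec-13-en-1-yl)phenoxy]benzene | COc1cccc(C=C)c1Oc1cccc(CCCCCCCCCCCCC=C)c1
F4 | step 3 | mono-methoxy macrocyclic monoene, ring B C6–CH=CH–(CH2)12–C3′ ring A (E drawn; geometric mixture expected) | COc1cccc(/C=C/CCCCCCCCCCCCc2cccc(c2)O3)c13
F5 | step 5 | 2-(3-formyl-5-methoxyphenoxy)-3,5-dimethoxybenzaldehyde | COc1cc(OC)c(Oc2cc(OC)cc(C=O)c2)c(C=O)c1
F6 | step 5 | trimethoxy macrocyclic diene (OMe at C2, C4 and C5′; Z,Z drawn; geometric mixture expected) | COc1cc(OC)c2c(c1)/C=C\CCCCCCCCCC/C=C\c1cc(OC)cc(c1)O2
F7 | step 5 | tri-O-methyl ether of the target (OMe at C2, C4 and C5′) | COc1cc(OC)c2c(c1)CCCCCCCCCCCCCCc1cc(OC)cc(c1)O2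
F0 | step 1 | none | none
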